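**Retrosynthetic overview**
1. Planaic acid ⇒ (TFA, then MeI/K2CO3 in reverse) its tert-butyl ester with free 2-OH and 4-OH on ring A. Ring B is bought intact as methyl olivetolate, so ring A is the only ring to be built.
2. The plan rests on ring A, the 2,4-dioxygenated 6-pentylbenzoyl ring, being an olivetolate: a folded 3,5,7-trioxododecanoyl chain whose C2 and C7 are ring A C1 and C6. Cutting that C1–C6 bond (aldol aromatisation) leaves the ring B aryl ester of the open-chain triketo acid.
3. Triketo aryl ester ⇒ ring B phenol + acylketene (a diketo-dioxinone minus acetone). The hindered depside C(=O)–O bond is therefore made before ring A exists.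
4. Diketo-dioxinone ⇒ 2,2,6-trimethyl-1,3-dioxin-4-one + acetyl chloride + the Weinreb amide of hexanoic acid (two Claisen acylations). Ring B phenol ⇒ methyl olivetolate (4-O-benzyl, 2-O-methyl, methyl-to-tert-butyl ester exchange, hydrogenolysis).

Key step: step 10

Remark: the 1,3-dicarbonyl compounds (3, 6, 13, 14, 15) are drawn as keto tautomers; in solution they should be largely enolised, which does not change any step.

Step 1
Reactants: 1 2,2,6-trimethyl-4H-1,3-dioxin-4-one; 2 acetyl chloride
Product: 3 2,2-dimethyl-6-(2-oxopropyl)-4H-1,3-dioxin-4-one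
Conditions: 1 (2 equiv), LiN(SiMe3)2 (2 equiv), THF, −78 °C; then 2 (1 equiv), −78 °C; 1 M aq. HCl quench
Reagents that add atoms: none
Why: Kinetic deprotonation of the 6-methyl group gives the lithium dienolate, which undergoes vinylogous Claisen C-acylation with the acid chloride, the second equivalent of dienolate covering deprotonation of the more acidic β-keto product.

Step 2
Reactants: 4 hexanoyl chloride
Product: 5 N-methoxy-N-methylhexanamide
Conditions: MeNH(OMe)·HCl, Et3N (2.2 equiv), CH2Cl2, 0 °C → rt
Reagents that add atoms: N,O-dimethylhydroxylamine hydrochloride, CNOC.Cl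
Why: Schotten–Baumann-type N-acylation of the hydroxylamine gives the Weinreb amide, chosen because its chelated tetrahedral adduct prevents over-addition in the next step.

Step 3
Reactants: 3 2,2-dimethyl-6-(2-oxopropyl)-4H-1,3-dioxin-4-one; 5 N-methoxy-N-methylhexanamide
Product: 6 6-(2,4-dioxononyl)-2,2-dimethyl-4H-1,3-dioxin-4-one
Conditions: LiN(i-Pr)2 (2.2 equiv), THF, −78 → −40 °C; then 5, −78 → −20 °C; 1 M aq. HCl to pH 3, 0 °C
Reagents that add atoms: none
Why: The dianion of the β-keto-dioxinone reacts at its more basic terminal carbon in a Claisen acylation that stops at the chelated Weinreb adduct, so one hexanoyl group is added and the 1,3-diketone appears only on quench.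

Step 4
Reactants: 7 methyl 2,4-dihydroxy-6-pentylbenzoate (methyl olivetolate)
Product: 8 methyl 4-(benzyloxy)-2-hydroxy-6-pentylbenzoate
Conditions: BnBr (1.05 equiv), K2CO3, acetone, reflux
Reagents that add atoms: benzyl bromide, BrCc1ccccc1
Why: Williamson etherification is selective for the 4-OH because the 2-OH is held in a hydrogen bond to the ester carbonyl and is less acidic and less accessible.

Step 5
Reactants: 8 methyl 4-(benzyloxy)-2-hydroxy-6-pentylbenzoate
Product: 9 methyl 4-(benzyloxy)-2-methoxy-6-pentylbenzoate
Conditions: MeI (excess), K2CO3, DMF, 50 °C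
Reagents that add atoms: iodomethane, CI
Why: Williamson O-methylation of the remaining chelated phenol proceeds under more forcing conditions in a polar aprotic solvent, no other acidic site being left.

Step 6
Reactants: 9 methyl 4-(benzyloxy)-2-methoxy-6-pentylbenzoate
Product: 10 4-(benzyloxy)-2-methoxy-6-pentylbenzoic acid
Conditions: KOH, DMSO/H2O (4:1), 90 °C; then 1 M aq. HCl, 0 °C
Reagents that add atoms: potassium hydroxide, [K+].[OH-]
Why: Saponification (acyl–oxygen cleavage) of the di-ortho-substituted benzoate is made possible by the poorly solvated hydroxide of aqueous DMSO, the ethers being inert and cold acidification avoiding protodecarboxylation.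

Step 7
Reactants: 10 4-(benzyloxy)-2-methoxy-6-pentylbenzoic acid
Product: 11 tert-butyl 4-(benzyloxy)-2-methoxy-6-pentylbenzoate
Conditions: Me2NCH(Ot-Bu)2 (4 equiv), toluene, 80 °C
Reagents that add atoms: N,N-dimethylformamide di-tert-butyl acetal, CN(C)C(OC(C)(C)C)OC(C)(C)C
Why: The formamide acetal esterifies by O-alkylation of the carboxylate with a tert-butyl cation equivalent, so the bond forms at oxygen and the two ortho groups that shield the carbonyl carbon do not interfere.

Step 8
Reactants: 11 tert-butyl 4-(benzyloxy)-2-methoxy-6-pentylbenzoate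
Product: 12 tert-butyl 4-hydroxy-2-methoxy-6-pentylbenzoate
Conditions: H2 (1 atm), Pd/C, EtOAc, rt
Reagents that add atoms: none
Why: Catalytic hydrogenolysis cleaves the benzyl aryl ether, while the tert-butyl ester, the methyl ether and the arene are untouched at 1 atm and rt.

Step 9
Reactants: 6 6-(2,4-dioxononyl)-2,2-dimethyl-4H-1,3-dioxin-4-one; 12 tert-butyl 4-hydroxy-2-methoxy-6-pentylbenzoate
Product: 14 tert-butyl 2-methoxy-6-pentyl-4-[(3,5,7-trioxododecanoyl)oxy]benzoate, via diketo acylketene 13 (not isolated)
Conditions: 6 (1.2 equiv), 12 (1 equiv), toluene (0.3 M), 110 °C, N2; evaporate, use crude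
Reagents that add atoms: none
Why: Thermal retro-hetero-Diels–Alder fragmentation of the dioxinone releases acetone and an acylketene whose unhindered sp carbon is captured by the phenol O–H to give the aryl β-keto ester, a concentrated solution favouring this intermolecular capture over internal O-cyclisation to a pyrone.

Step 10
Reactants: 14 tert-butyl 2-methoxy-6-pentyl-4-[(3,5,7-trioxododecanoyl)oxy]benzoate
Product: 16 tert-butyl 4-[(2,4-dihydroxy-6-pentylbenzoyl)oxy]-2-methoxy-6-pentylbenzoate, via cyclic aldol adduct 15 (not isolated)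
Conditions: Et3N (2 equiv), CH2Cl2, 0 °C → rt; pH 5 buffer wash
Reagents that add atoms: none
Why: Et3N reversibly generates the ammonium enolate of the polyketone chain, and the C2 carbanion, stabilised by the C1 aryl ester and the C3 ketone, adds to the C7 ketone to give the cyclic aldol adduct 15; E1cB loss of water and two enolisations then give the resorcinol ring, so the new C2–C7 bond becomes the C1–C6 bond of ring A. The closest known reaction type is the amine- or carbonate-induced aldol aromatisation of 3,5,7-triketo alkyl esters obtained by acylketene trapping, the polyketide folding that leads to olivetolic acid; here the ester is an aryl ester. Ring A closes in a 6-(enolexo)-exo-trig mode when the nucleophile is written as the ester enolate (6-(enolendo)-exo-trig when written as the C3 enolate), both favourable. No stereocenter has to be controlled, because the two sp3 centres of 15 vanish on aromatisation, which also makes the closure irreversible. The step needs aldol closure (C2 onto C7) to outrun Claisen closure (C6 onto C1) and lactonisation of the C5 enol oxygen onto C1, both of which would expel the ring B aryloxide. This should be secured by a non-nucleophilic amine in an aprotic solvent at 0 °C (no metal alkoxide to template the Claisen path, no protic nucleophile), by the higher electrophilicity of the C7 ketone compared with the ester carbon, and by the modest leaving-group ability of the ring B aryloxide, whose para ester is twisted out of conjugation by its two ortho substituents.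

Step 11
Reactants: 16 tert-butyl 4-[(2,4-dihydroxy-6-pentylbenzoyl)oxy]-2-methoxy-6-pentylbenzoate
Product: 17 tert-butyl 4-[(2,4-dimethoxy-6-pentylbenzoyl)oxy]-2-methoxy-6-pentylbenzoate
Conditions: MeI (excess), K2CO3, DMF, rt → 40 °C
Reagents that add atoms: iodomethane, CI
Why: Williamson O-methylation of both phenols, the chelated 2-OH requiring excess MeI in DMF, while the di-ortho-substituted depside ester and the tert-butyl ester are sterically shielded from carbonate and phenoxide attack.

Step 12
Reactants: 17 tert-butyl 4-[(2,4-dimethoxy-6-pentylbenzoyl)oxy]-2-methoxy-6-pentylbenzoate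
Product: 18 planaic acid, 4-[(2,4-dimethoxy-6-pentylbenzoyl)oxy]-2-methoxy-6-pentylbenzoic acid
Conditions: TFA/CH2Cl2 (1:4), 0 °C → rt
Reagents that add atoms: none
Why: Acidolysis of the tert-butyl ester by alkyl–oxygen ionisation (E1) releases isobutene and the free acid, while the aryl ester and the methyl ethers, which cannot ionise in this way, are stable to anhydrous TFA.

**Compound list**
1 | 2,2,6-trimethyl-4H-1,3-dioxin-4-one | CC1=CC(=O)OC(C)(C)O1 | starting material
2 | acetyl chloride | CC(=O)Cl | starting material
3 | 2,2-dimethyl-6-(2-oxopropyl)-4H-1,3-dioxin-4-one | CC(=O)CC1=CC(=O)OC(C)(C)O1 | intermediate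
4 | hexanoyl chloride | CCCCCC(=O)Cl | starting material
5 | N-methoxy-N-methylhexanamide | CCCCCC(=O)N(C)OC | intermediate
6 | 6-(2,4-dioxononyl)-2,2-dimethyl-4H-1,3-dioxin-4-one | CCCCCC(=O)CC(=O)CC1=CC(=O)OC(C)(C)O1 | intermediate
7 | methyl 2,4-dihydroxy-6-pentylbenzoate (methyl olivetolate) | CCCCCc1cc(O)cc(O)c1C(=O)OC | starting material
8 | methyl 4-(benzyloxy)-2-hydroxy-6-pentylbenzoate | CCCCCc1cc(OCc2ccccc2)cc(O)c1C(=O)OC | intermediate
9 | methyl 4-(benzyloxy)-2-methoxy-6-pentylbenzoate | CCCCCc1cc(OCc2ccccc2)cc(OC)c1C(=O)OC | intermediate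
10 | 4-(benzyloxy)-2-methoxy-6-pentylbenzoic acid | CCCCCc1cc(OCc2ccccc2)cc(OC)c1C(=O)O | intermediate
11 | tert-butyl 4-(benzyloxy)-2-methoxy-6-pentylbenzoate | CCCCCc1cc(OCc2ccccc2)cc(OC)c1C(=O)OC(C)(C)C | intermediate
12 | tert-butyl 4-hydroxy-2-methoxy-6-pentylbenzoate | CCCCCc1cc(O)cc(OC)c1C(=O)OC(C)(C)C | intermediate
13 | diketo acylketene, dodec-1-ene-1,3,5,7-tetrone | CCCCCC(=O)CC(=O)CC(=O)C=C=O | intermediate
14 | tert-butyl 2-methoxy-6-pentyl-4-[(3,5,7-trioxododecanoyl)oxy]benzoate | CCCCCC(=O)CC(=O)CC(=O)CC(=O)Oc1cc(CCCCC)c(C(=O)OC(C)(C)C)c(OC)c1 | intermediate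
15 | cyclic aldol adduct, tert-butyl 4-[(2-hydroxy-4,6-dioxo-2-pentylcyclohexane-1-carbonyl)oxy]-2-methoxy-6-pentylbenzoate (diastereomer mixture, configuration not defined) | CCCCCC1(O)CC(=O)CC(=O)C1C(=O)Oc1cc(CCCCC)c(C(=O)OC(C)(C)C)c(OC)c1 | intermediate
16 | tert-butyl 4-[(2,4-dihydroxy-6-pentylbenzoyl)oxy]-2-methoxy-6-pentylbenzoate | CCCCCc1cc(O)cc(O)c1C(=O)Oc1cc(CCCCC)c(C(=O)OC(C)(C)C)c(OC)c1 | intermediate
17 | tert-butyl 4-[(2,4-dimethoxy-6-pentylbenzoyl)oxy]-2-methoxy-6-pentylbenzoate | CCCCCc1cc(OC)cc(OC)c1C(=O)Oc1cc(CCCCC)c(C(=O)OC(C)(C)C)c(OC)c1 | intermediate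
18 | planaic acid, 4-[(2,4-dimethoxy-6-pentylbenzoyl)oxy]-2-methoxy-6-pentylbenzoic acid | CCCCCc1cc(OC(=O)c2c(CCCCC)cc(OC)cc2OC)cc(OC)c1C(=O)O | target

**Step count**
Total: 12 steps. Longest linear sequence: 9 steps (7 → 8 → 9 → 10 → 11 → 12 → 14 → 16 → 17 → 18, steps 4 to 12).

**Steps most likely to fail**

1. Step 10 (key step). What may go wrong: loss of the ring B aryloxide from the activated ester faster than the C2-to-C7 aldol closure. This could happen by Claisen closure of C6 onto C1, by lactonisation of the C5 enol oxygen onto C1, or by E1cB fragmentation back to the acylketene. Fallback (classical depside esterification with ring A made beforehand): setting out from 7, exhaustive methylation (MeI, K2CO3, DMF) would give methyl 2,4-dimethoxy-6-pentylbenzoate F1. Saponification (KOH, DMSO/H2O, 90 °C) would give 2,4-dimethoxy-6-pentylbenzoic acid F2, and (COCl)2 with catalytic DMF in CH2Cl2 would give 2,4-dimethoxy-6-pentylbenzoyl chloride F3. Acylation of the sodium aryloxide of 12 (NaH, THF, 0 °C → reflux) with F3 would give 17 directly, where the route is rejoined before step 12.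

2. Step 9. What may go wrong: internal capture of the acylketene by the C5 enol oxygen (pyrone formation), or ketene dimerisation, outpacing the intermolecular addition of the weakly nucleophilic phenol. Fallback (ring first, ester second): setting out from 6, Et3N in CH2Cl2 should bring about aldol aromatisation of the intact diketo-dioxinone (dioxinone C5 onto the terminal ketone) to 7-hydroxy-2,2-dimethyl-5-pentyl-4H-1,3-benzodioxin-4-one F4. Methylation (MeI, K2CO3, acetone) would give 7-methoxy-2,2-dimethyl-5-pentyl-4H-1,3-benzodioxin-4-one F5. Acyl transfer from F5 to the sodium aryloxide of 12 (NaH, THF/DMF, 60 °C), with loss of acetone, would give tert-butyl 4-[(2-hydroxy-4-methoxy-6-pentylbenzoyl)oxy]-2-methoxy-6-pentylbenzoate F6; the aryloxide opening is the demanding operation of this sequence. Methylation of the remaining phenol (MeI, K2CO3, DMF) returns to the route at 17.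

3. Step 3. What may go wrong: incomplete dianion formation, proton transfer between the dianion and the Weinreb amide, or acylation at the internal carbon, leading to low conversion. Fallback (soft-enolisation acylation followed by decarboxylation): setting out from 1, LiN(SiMe3)2 and then allyl 3-chloro-3-oxopropanoate would give allyl 4-(2,2-dimethyl-4-oxo-4H-1,3-dioxin-6-yl)-3-oxobutanoate F7. C-Acylation with 4 mediated by MgCl2 and pyridine in CH2Cl2 would give allyl 2-[(2,2-dimethyl-4-oxo-4H-1,3-dioxin-6-yl)acetyl]-3-oxooctanoate F8. Pd(PPh3)4, a zerovalent palladium complex, with morpholine in THF would remove the allyl group, and decarboxylation returns to the route at 6.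

**Further compounds**
F1 | step 10 | methyl 2,4-dimethoxy-6-pentylbenzoate | CCCCCc1cc(OC)cc(OC)c1C(=O)OC
F2 | step 10 | 2,4-dimethoxy-6-pentylbenzoic acid | CCCCCc1cc(OC)cc(OC)c1C(=O)O
F3 | step 10 | 2,4-dimethoxy-6-pentylbenzoyl chloride | CCCCCc1cc(OC)cc(OC)c1C(=O)Cl
F4 | step 9 | 7-hydroxy-2,2-dimethyl-5-pentyl-4H-1,3-benzodioxin-4-one | CCCCCc1cc(O)cc2c1C(=O)OC(C)(C)O2
F5 | step 9 | 7-methoxy-2,2-dimethyl-5-pentyl-4H-1,3-benzodioxin-4-one | CCCCCc1cc(OC)cc2c1C(=O)OC(C)(C)O2
F6 | step 9 | tert-butyl 4-[(2-hydroxy-4-methoxy-6-pentylbenzoyl)oxy]-2-methoxy-6-pentylbenzoate | CCCCCc1cc(OC)cc(O)c1C(=O)Oc1cc(CCCCC)c(C(=O)OC(C)(C)C)c(OC)c1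
F7 | step 3 | allyl 4-(2,2-dimethyl-4-oxo-4H-1,3-dioxin-6-yl)-3-oxobutanoate | C=CCOC(=O)CC(=O)CC1=CC(=O)OC(C)(C)O1
F8 | step 3 | allyl 2-[(2,2-dimethyl-4-oxo-4H-1,3-dioxin-6-yl)acetyl]-3-oxooctanoate | C=CCOC(=O)C(C(=O)CCCCC)C(=O)CC1=CC(=O)OC(C)(C)O1
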